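**Retrosynthetic overview** (ring A = lactone whose C3 benzyl belongs to the biaryl; ring B = lactone whose C4 benzyl belongs to the biaryl)
1. Target ⇒ tetrabenzyl ether (debenzylation) ⇒ bis-lactone lacking only the outer C3 benzyl of ring B, which is added by enediolate alkylation anti to the C4 substituent.
2. Bis-lactone ⇒ one open-chain biaryl with ring A masked as a Seebach acetal acid and ring B as a 3-arylpropanal. Aldol with ethyl glyoxylate, then borane and acid, closes both γ-lactones in the same operation.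
3. Open-chain biaryl ⇒ Suzuki union of an aryl bromide (the acetal acid) with a cinnamaldehyde boronate. Both core arenes come from 5-bromovanillin.
4. Acetal acid ⇒ (R)-malate by two ordered benzylations: C3 first with the outer arene, C2 second with the core arene. The order fixes the head-to-tail regiochemistry.
5. Ring order: the four arenes are bought; lactones A and B form together in step 11.

Assumption: the biaryl axis carries only two ortho substituents and rotates freely, so no axial stereochemistry has to be set.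

**Step 1**
Reactants: 1 5-bromovanillin (3-bromo-4-hydroxy-5-methoxybenzaldehyde)
Product: 2 4-(benzyloxy)-3-bromo-5-methoxybenzaldehyde
Conditions: BnBr, K2CO3, DMF, 60 °C
Reagents that add atoms: benzyl bromide, BrCc1ccccc1
Why: Williamson ether synthesis on the acidic phenol; the benzyl ether survives all later steps and leaves by hydrogenolysis at the end.

**Step 2**
Reactants: 2 4-(benzyloxy)-3-bromo-5-methoxybenzaldehyde
Product: 3 2-(benzyloxy)-1-bromo-5-(bromomethyl)-3-methoxybenzene
Conditions: LiBr, Me3SiCl, (HMe2Si)2O, MeCN, 0 °C to rt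
Reagents that add atoms: lithium bromide, [Li+].[Br-]
Why: Reductive bromination of an aromatic aldehyde, in which the hydrosilane reduces the Me3SiBr-activated carbonyl and bromide displaces the benzylic silyl ether, so no separate alcohol stage is needed.

**Step 3**
Reactants: 4 [4-(benzyloxy)-3-methoxyphenyl]methanol
Product: 5 1-(benzyloxy)-4-(bromomethyl)-2-methoxybenzene
Conditions: PBr3, Et2O, 0 °C
Reagents that add atoms: phosphorus tribromide, BrP(Br)Br
Why: Standard conversion of an electron-rich benzylic alcohol to the bromide through the phosphite ester; the product is used fresh.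

**Step 4**
Reactants: 6 diisopropyl (R)-malate; 5 1-(benzyloxy)-4-(bromomethyl)-2-methoxybenzene
Product: 7 diisopropyl (2R,3S)-2-hydroxy-3-[4-(benzyloxy)-3-methoxybenzyl]butanedioate
Conditions: LiN(SiMe3)2 (2.1 equiv), THF, −78 to −20 °C; 5, −78 to 0 °C
Reagents that add atoms: none
Why: Fráter–Seebach alkylation, in which the lithium-chelated alkoxide enolate is benzylated on the open face to give the anti (2R,3S) product (about 9:1, minor isomer removed at 9), and the new centre becomes C4 of ring A.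

**Step 5**
Reactants: 7 diisopropyl (2R,3S)-2-hydroxy-3-[4-(benzyloxy)-3-methoxybenzyl]butanedioate
Product: 8 (2R,3S)-2-hydroxy-3-[4-(benzyloxy)-3-methoxybenzyl]butanedioic acid
Conditions: KOH, THF/H2O, rt; HCl
Reagents that add atoms: potassium hydroxide, [K+].[OH-]
Why: Ester saponification at room temperature, where the dicarboxylate resists enolisation, so neither centre is scrambled.

**Step 6**
Reactants: 8 (2R,3S)-2-hydroxy-3-[4-(benzyloxy)-3-methoxybenzyl]butanedioic acid
Product: 9 (2S)-3-[4-(benzyloxy)-3-methoxyphenyl]-2-[(2R,4R)-2-tert-butyl-5-oxo-1,3-dioxolan-4-yl]propanoic acid (cis acetal)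
Conditions: t-BuCHO, p-TsOH (cat.), H2SO4 (cat.), pentane/CH2Cl2, reflux, water separator
Reagents that add atoms: pivalaldehyde, CC(C)(C)C=O
Why: Seebach acetalisation picks the α-hydroxy acid (five-membered ring) over the β-carboxyl and gives the cis acetal under thermodynamic control; crystallisation also removes the minor isomer from step 4.

**Step 7**
Reactants: 9 cis acetal acid; 3 2-(benzyloxy)-1-bromo-5-(bromomethyl)-3-methoxybenzene
Product: 10 (2S)-3-[4-(benzyloxy)-3-methoxyphenyl]-2-{(2R,4R)-4-[4-(benzyloxy)-3-bromo-5-methoxybenzyl]-2-tert-butyl-5-oxo-1,3-dioxolan-4-yl}propanoic acid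
Conditions: LiN(SiMe3)2 (3 equiv), THF, −78 °C; 3, −78 to −30 °C
Reagents that add atoms: none
Why: Self-regeneration of stereocentres, in which the carboxylate enolate is alkylated anti to the tert-butyl group so benzyl replaces H with retention, setting the quaternary carbinol carbon (C3 of ring A, R).

**Step 8**
Reactants: 2 4-(benzyloxy)-3-bromo-5-methoxybenzaldehyde; 11 (triphenylphosphoranylidene)acetaldehyde
Product: 12 (E)-3-[4-(benzyloxy)-3-bromo-5-methoxyphenyl]prop-2-enal
Conditions: toluene, 80 °C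
Reagents that add atoms: none
Why: Wittig olefination with a stabilised ylide gives the E enal, a two-carbon homologue with no enolisable hydrogen, so it tolerates the coupling base.

**Step 9**
Reactants: 12 (E)-3-[4-(benzyloxy)-3-bromo-5-methoxyphenyl]prop-2-enal; 10 bromo acetal acid
Product: 14 biaryl enal acid (10 with Br replaced by the 2-(benzyloxy)-3-methoxy-5-[(E)-3-oxoprop-1-enyl]phenyl group), via pinacol boronate 13 (not isolated)
Conditions: B2pin2, KOAc, PdCl2(dppf) (5 mol%), dioxane, 90 °C; then 10, CsF, Pd(OAc)2/SPhos (5/10 mol%), 80 °C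
Reagents that add atoms: bis(pinacolato)diboron, CC1(C)OB(OC1(C)C)B1OC(C)(C)C(C)(C)O1 (its boryl group is found in 13 only)
Why: Miyaura borylation followed by Suzuki–Miyaura coupling, where anhydrous fluoride activation spares the acyl acetal, the acid travels as its caesium salt, and SPhos handles the two ortho benzyloxy groups.

**Step 10**
Reactants: 14 biaryl enal acid
Product: 15 biaryl propanal acid (14 with the enal arm reduced to 3-oxopropyl)
Conditions: diethyl 2,6-dimethyl-1,4-dihydropyridine-3,5-dicarboxylate (1.1 equiv), Bn2NH·CF3CO2H (10 mol%), THF, rt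
Reagents that add atoms: none
Why: Iminium-catalysed transfer hydrogenation reduces only the conjugated C=C and leaves benzyl ethers, acetal, acid and aldehyde untouched.

**Step 11 (key step)**
Reactants: 15 biaryl propanal acid; 16 ethyl glyoxylate
Product: 19 tri-O-benzyl bis-lactone (ring A complete; ring B = (3R,4R)-3-hydroxy-4-arylmethyl lactone), via aldol adduct 17 (not isolated), via primary diol 18 (not isolated)
Conditions: (S)-α,α-bis[3,5-bis(trifluoromethyl)phenyl]pyrrolidine-2-methanol (20 mol%), 16 (3 equiv), MeCN/H2O, rt; extraction; BH3·THF, THF, 0 °C; MeOH; TFA, CH2Cl2, rt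
Reagents that add atoms: none
Why: A diarylprolinol enamine cross-aldol (hydrogen-bond-directed, same facial sense as L-proline, anti adduct) sets C4 of ring B as R; borane then reduces only CO2H and CHO; acid finally makes each new primary alcohol attack its neighbouring acyl group (ester exchange for ring B, opening of the acyl acetal with loss of pivalaldehyde for ring A), so both γ-lactones close together.

**Step 12**
Reactants: 19 tri-O-benzyl bis-lactone; 5 1-(benzyloxy)-4-(bromomethyl)-2-methoxybenzene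
Product: 20 tetra-O-benzyl ether of the target
Conditions: LiN(i-Pr)2 (3.3 equiv), THF/DMPU, −78 °C; 5 (1.2 equiv), −78 to −40 °C
Reagents that add atoms: none
Why: Alkylation of the α-hydroxy lactone enediolate, where the benzyl bromide enters anti to the C4 arylmethyl group, leaving OH cis to it (C3 of ring B, R); ring A has no α-hydrogen and only lends its alkoxide.

**Step 13**
Reactants: 20 tetra-O-benzyl ether of the target
Product: 21 target CNP0218652.1
Conditions: H2 (1 atm), Pd/C (10 wt%), EtOAc/EtOH, rt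
Reagents that add atoms: none
Why: Hydrogenolysis of the four aryl benzyl ethers; lactones, tertiary alcohols and all four stereocentres are inert to it.

**Compound list**
1 | 5-bromovanillin | O=Cc1cc(OC)c(O)c(Br)c1 | starting material
2 | 4-(benzyloxy)-3-bromo-5-methoxybenzaldehyde | O=Cc1cc(OC)c(OCc2ccccc2)c(Br)c1 | intermediate
3 | 2-(benzyloxy)-1-bromo-5-(bromomethyl)-3-methoxybenzene | BrCc1cc(OC)c(OCc2ccccc2)c(Br)c1 | intermediate
4 | [4-(benzyloxy)-3-methoxyphenyl]methanol | OCc1ccc(OCc2ccccc2)c(OC)c1 | starting material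
5 | 1-(benzyloxy)-4-(bromomethyl)-2-methoxybenzene | BrCc1ccc(OCc2ccccc2)c(OC)c1 | intermediate
6 | diisopropyl (R)-malate | CC(C)OC(=O)C[C@@H](O)C(=O)OC(C)C | starting material
7 | diisopropyl (2R,3S)-2-hydroxy-3-[4-(benzyloxy)-3-methoxybenzyl]butanedioate | CC(C)OC(=O)[C@@H](Cc1ccc(OCc2ccccc2)c(OC)c1)[C@@H](O)C(=O)OC(C)C | intermediate
8 | (2R,3S)-2-hydroxy-3-[4-(benzyloxy)-3-methoxybenzyl]butanedioic acid | OC(=O)[C@@H](Cc1ccc(OCc2ccccc2)c(OC)c1)[C@@H](O)C(=O)O | intermediate
9 | (2S)-3-[4-(benzyloxy)-3-methoxyphenyl]-2-[(2R,4R)-2-tert-butyl-5-oxo-1,3-dioxolan-4-yl]propanoic acid | O=C1O[C@H](C(C)(C)C)O[C@@H]1[C@H](Cc2ccc(OCc3ccccc3)c(OC)c2)C(=O)O | intermediate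
10 | (2S)-3-[4-(benzyloxy)-3-methoxyphenyl]-2-{(2R,4R)-4-[4-(benzyloxy)-3-bromo-5-methoxybenzyl]-2-tert-butyl-5-oxo-1,3-dioxolan-4-yl}propanoic acid | O=C1O[C@H](C(C)(C)C)O[C@]1(Cc2cc(OC)c(OCc3ccccc3)c(Br)c2)[C@H](Cc2ccc(OCc3ccccc3)c(OC)c2)C(=O)O | intermediate
11 | (triphenylphosphoranylidene)acetaldehyde | O=CC=P(c1ccccc1)(c1ccccc1)c1ccccc1 | starting material
12 | (E)-3-[4-(benzyloxy)-3-bromo-5-methoxyphenyl]prop-2-enal | O=C/C=C/c1cc(OC)c(OCc2ccccc2)c(Br)c1 | intermediate
13 | (E)-3-[4-(benzyloxy)-3-methoxy-5-(4,4,5,5-tetramethyl-1,3,2-dioxaborolan-2-yl)phenyl]prop-2-enal | O=C/C=C/c1cc(OC)c(OCc2ccccc2)c(B2OC(C)(C)C(C)(C)O2)c1 | intermediate (not isolated)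
14 | biaryl enal acid (acetal acid of ring A joined at C5 to the cinnamaldehyde arene) | O=C1O[C@H](C(C)(C)C)O[C@]1(Cc2cc(OC)c(OCc3ccccc3)c(-c3cc(/C=C/C=O)cc(OC)c3OCc3ccccc3)c2)[C@H](Cc2ccc(OCc3ccccc3)c(OC)c2)C(=O)O | intermediate
15 | biaryl propanal acid | O=C1O[C@H](C(C)(C)C)O[C@]1(Cc2cc(OC)c(OCc3ccccc3)c(-c3cc(CCC=O)cc(OC)c3OCc3ccccc3)c2)[C@H](Cc2ccc(OCc3ccccc3)c(OC)c2)C(=O)O | intermediate
16 | ethyl glyoxylate | CCOC(=O)C=O | starting material
17 | aldol adduct: 15 whose propanal arm has become the ethyl (2R,3S)-3-formyl-2-hydroxybutanoate arm | O=C1O[C@H](C(C)(C)C)O[C@]1(Cc2cc(OC)c(OCc3ccccc3)c(-c3cc(C[C@H](C=O)[C@@H](O)C(=O)OCC)cc(OC)c3OCc3ccccc3)c2)[C@H](Cc2ccc(OCc3ccccc3)c(OC)c2)C(=O)O | intermediate (not isolated)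
18 | primary diol: 17 with CO2H and CHO both reduced to CH2OH | O=C1O[C@H](C(C)(C)C)O[C@]1(Cc2cc(OC)c(OCc3ccccc3)c(-c3cc(C[C@H](CO)[C@@H](O)C(=O)OCC)cc(OC)c3OCc3ccccc3)c2)[C@H](Cc2ccc(OCc3ccccc3)c(OC)c2)CO | intermediate (not isolated)
19 | tri-O-benzyl bis-lactone: ring A (3R,4R) complete, ring B (3R,4R)-3-hydroxy-4-arylmethyl | COc1cc(C[C@@H]2COC(=O)[C@@]2(O)Cc2cc(OC)c(OCc3ccccc3)c(-c3cc(C[C@@H]4COC(=O)[C@@H]4O)cc(OC)c3OCc3ccccc3)c2)ccc1OCc1ccccc1 | intermediate
20 | tetra-O-benzyl ether of the target | COc1cc(C[C@@H]2COC(=O)[C@@]2(O)Cc2cc(OC)c(OCc3ccccc3)c(-c3cc(C[C@@H]4COC(=O)[C@@]4(O)Cc4ccc(OCc5ccccc5)c(OC)c4)cc(OC)c3OCc3ccccc3)c2)ccc1OCc1ccccc1 | intermediate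
21 | CNP0218652.1, both lactones (3R,4R) | COc1cc(C[C@@H]2COC(=O)[C@@]2(O)Cc2cc(OC)c(O)c(-c3cc(C[C@@H]4COC(=O)[C@@]4(O)Cc4ccc(O)c(OC)c4)cc(OC)c3O)c2)ccc1O | target

**Step count**
Total: 13 steps. Longest linear sequence: 10 steps (4 → 5 → 7 → 8 → 9 → 10 → 14 → 15 → 19 → 20 → 21).

**Three steps most likely to fail**

**Step 9.** Two ortho-alkoxy arenes have to be coupled in the presence of a free acid and a base-labile acyl acetal. The fallback sets out from 10 and comes back at 19.
- 10 is treated first with BH3·THF and then TFA. This gives the robust bromo lactone (3R,4R)-3-[4-(benzyloxy)-3-bromo-5-methoxybenzyl]-4-[4-(benzyloxy)-3-methoxybenzyl]-3-hydroxyoxolan-2-one F1.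
- F1 is coupled with 13 and gives the enal lactone F2.
- Hantzsch ester reduction of F2 gives the propanal lactone F3.
- The diarylprolinol aldol of F3 with 16, followed by NaBH4 and acid, closes ring B and delivers 19.

**Step 11.** The amine catalyst may be slowed by the carboxylic acid of the large substrate, and borane has to spare the α-hydroxy ester. The fallback sets out from 12 and comes back at 19.
- 12 is reduced with the Hantzsch ester to 3-[4-(benzyloxy)-3-bromo-5-methoxyphenyl]propanal F4.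
- The aldol with 16 is run on this small, acid-free aldehyde. NaBH4 and acid then give (3R,4R)-4-[4-(benzyloxy)-3-bromo-5-methoxybenzyl]-3-hydroxyoxolan-2-one F5.
- Miyaura borylation of F5 gives the lactone boronate F6.
- Coupling of F6 with 10 gives the lactone acetal acid F7.
- BH3·THF and then TFA close ring A and give 19.

**Step 12.** The tri-lithiated species may be poorly soluble or be alkylated on oxygen. The fallback sets out from 19 and comes back at 21.
- The same enediolate is added to commercial 4-(benzyloxy)-3-methoxybenzaldehyde, an aldol addition that is also anti to the C4 group. This gives the benzylic carbinol F8 as a mixture at the new carbinol carbon.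
- One hydrogenolysis (H2, Pd/C, EtOH/AcOH, 50 °C) removes the benzylic hydroxyl group together with all benzyl ethers and gives 21 directly.

**Further compounds**
F1 | step 9 | (3R,4R)-3-[4-(benzyloxy)-3-bromo-5-methoxybenzyl]-4-[4-(benzyloxy)-3-methoxybenzyl]-3-hydroxyoxolan-2-one | COc1cc(C[C@@H]2COC(=O)[C@@]2(O)Cc2cc(OC)c(OCc3ccccc3)c(Br)c2)ccc1OCc1ccccc1
F2 | step 9 | enal lactone (F1 with Br replaced by the 2-(benzyloxy)-3-methoxy-5-[(E)-3-oxoprop-1-enyl]phenyl group) | COc1cc(C[C@@H]2COC(=O)[C@@]2(O)Cc2cc(OC)c(OCc3ccccc3)c(-c3cc(/C=C/C=O)cc(OC)c3OCc3ccccc3)c2)ccc1OCc1ccccc1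
F3 | step 9 | propanal lactone (F2 with the enal arm reduced to 3-oxopropyl) | COc1cc(C[C@@H]2COC(=O)[C@@]2(O)Cc2cc(OC)c(OCc3ccccc3)c(-c3cc(CCC=O)cc(OC)c3OCc3ccccc3)c2)ccc1OCc1ccccc1
F4 | step 11 | 3-[4-(benzyloxy)-3-bromo-5-methoxyphenyl]propanal | O=CCCc1cc(OC)c(OCc2ccccc2)c(Br)c1
F5 | step 11 | (3R,4R)-4-[4-(benzyloxy)-3-bromo-5-methoxybenzyl]-3-hydroxyoxolan-2-one | COc1cc(C[C@@H]2COC(=O)[C@@H]2O)cc(Br)c1OCc1ccccc1
F6 | step 11 | lactone boronate (F5 with Br replaced by the pinacol boronate group) | COc1cc(C[C@@H]2COC(=O)[C@@H]2O)cc(B2OC(C)(C)C(C)(C)O2)c1OCc1ccccc1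
F7 | step 11 | lactone acetal acid (10 with Br replaced by the aryl group of F6) | O=C1O[C@H](C(C)(C)C)O[C@]1(Cc2cc(OC)c(OCc3ccccc3)c(-c3cc(C[C@@H]4COC(=O)[C@@H]4O)cc(OC)c3OCc3ccccc3)c2)[C@H](Cc2ccc(OCc3ccccc3)c(OC)c2)C(=O)O
F8 | step 12 | benzylic carbinol (20 with one extra OH on the outer benzylic carbon of ring B, both epimers) | COc1cc(C[C@@H]2COC(=O)[C@@]2(O)Cc2cc(OC)c(OCc3ccccc3)c(-c3cc(C[C@@H]4COC(=O)[C@@]4(O)C(O)c4ccc(OCc5ccccc5)c(OC)c4)cc(OC)c3OCc3ccccc3)c2)ccc1OCc1ccccc1
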